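Assumptions: atoms are numbered as in aromadendranes (C1/C5 ring fusion, C2 acetal CH, C3=C4 enol ether, C6/C7/C11 cyclopropane, C10/C14 epoxide, C15 CH2OAc). (S)-Carvone, diethyl cyanomethylphosphonate and sodium malonaldehyde are taken as commercial.

## Retrosynthetic overview
1. Plagiochilin A ⇐ epoxy-lactol aldehyde 12 by one-pot reduction and bis-acetylation. 12 ⇐ lactol-directed epoxidation of the C10=C14 methylene in 11.
2. 11 ⇐ one photochemical operation on 10. Light converts the β-methyl enal into its dienol, which closes C1–C5 and C2–O, so the seven-membered ring and the dihydropyran form together.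
3. 10 ⇐ Knoevenagel condensation of dialdehyde 8 with malonaldehyde (C3, C4, C15). 8 ⇐ keto ester 5 plus a C2 phosphonate (C1, C2).
4. 5 ⇐ oxidative C–C cleavage of (–)-car-3-en-2-one 3 ⇐ (S)-carvone. C7 is the only stereocentre bought.
5. Ring order: cyclopropane first, the six-ring scaffold is cut open, cycloheptane and dihydropyran form at once, and the epoxide comes last.

## Route

**Step 1**
Reactants: 1, (S)-(+)-carvone
Product: 2, (5S)-5-(2-chloropropan-2-yl)-2-methylcyclohex-2-en-1-one
Conditions: dry HCl (g), CH2Cl2, 0 °C
Reagents that add atoms: hydrogen chloride, Cl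
Why: Markovnikov hydrochlorination occurs at the electron-rich isopropenyl group while the enone C=C is deactivated, and C5 is untouched.

**Step 2**
Reactants: 2
Product: 3, (1R,6S)-3,7,7-trimethylbicyclo[4.1.0]hept-3-en-2-one, (–)-car-3-en-2-one, cis-fused
Conditions: KOt-Bu, THF, –20 → 0 °C, short contact time
Reagents that add atoms: none
Why: The α′-enolate undergoes intramolecular 3-exo-tet alkylation (the classical carvone-to-carenone closure), only the cis-fused bicycle is geometrically possible so the new centre (C6) is dictated by the bought one (C7), and a short reaction time avoids eucarvone.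

**Step 3**
Reactants: 3
Product: 4, (1R,6S)-3-hydroxy-3,7,7-trimethylbicyclo[4.1.0]heptan-2-one (C3 epimers, this centre is destroyed in step 4)
Conditions: Mn(dpm)3 (5 mol %), PhSiH3, O2 (1 atm), i-PrOH, 0 °C; then P(OEt)3
Reagents that add atoms: dioxygen, O=O
Why: Mn–H hydrogen-atom-transfer reductive α-hydroxylation of the enone (Mukaiyama type) adds H• to the β-carbon, and the resulting α-keto radical carries no spin on a carbon attached to the cyclopropane, so the three-membered ring survives.

**Step 4**
Reactants: 4
Product: 5, methyl (1R,3S)-2,2-dimethyl-3-(3-oxobutyl)cyclopropane-1-carboxylate (cis)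
Conditions: Pb(OAc)4, MeOH/PhH 1:1, 0 °C → rt
Reagents that add atoms: methanol, CO
Why: Criegee-type α-ketol cleavage opens the ring into an ester terminus (C5) and a methyl ketone (C10, with its CH3 = C14), which differentiates the two ends without protecting groups.

**Step 5**
Reactants: 5; 6, diethyl (cyanomethyl)phosphonate
Product: 7, methyl (1R,3S)-3-[(3E)-4-cyano-3-methylbut-3-en-1-yl]-2,2-dimethylcyclopropane-1-carboxylate (E/Z about 3:1, carried on as the mixture)
Conditions: NaH, THF, 0 °C → rt
Reagents that add atoms: diethyl (cyanomethyl)phosphonate, CCOP(=O)(CC#N)OCC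
Why: Horner–Wadsworth–Emmons olefination takes place only at the ketone because the ester is inert, and the alkene geometry does not matter because it is photo-equilibrated in step 8.

**Step 6**
Reactants: 7
Product: 8, (2E)-5-[(1S,3R)-3-formyl-2,2-dimethylcyclopropyl]-3-methylpent-2-enal
Conditions: DIBAL-H (2.3 equiv), toluene, –78 °C; MeOH, then aq. tartaric acid
Reagents that add atoms: water, O (it supplies the enal oxygen on imine hydrolysis)
Why: At –78 °C DIBAL-H stops at the aluminium hemiacetal (from the ester) and the aluminium aldimine (from the nitrile), so both become aldehydes on work-up.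

**Step 7**
Reactants: 8; 9, sodium malonaldehyde
Product: 10, 2-({(1R,3S)-2,2-dimethyl-3-[(3E)-3-methyl-5-oxopent-3-en-1-yl]cyclopropyl}methylidene)propanedial
Conditions: 9 (1.05 equiv), AcOH (1.1 equiv), ethylenediammonium diacetate (5 mol %), 4 Å MS, CH2Cl2, 0 °C, dark; short SiO2 plug, used at once
Reagents that add atoms: sodium malonaldehyde, [Na+].[O-]/C=C/C=O
Why: Knoevenagel condensation takes place at the only non-vinylogous aldehyde because the β,β-dialkyl enal is much less electrophilic, and it gives a symmetric, highly electrophilic 1-oxadiene with no E/Z issue.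

**Step 8 (key step)**
Reactants: 10
Product: 11, tricyclic lactol aldehyde: a 2-hydroxy-3,4-dihydro-2H-pyran-5-carbaldehyde cis-fused (H1/H5 cis) to a 10-methylene-cycloheptane that carries the cis-fused gem-dimethylcyclopropane, with the pyran anti to the CMe2 bridge (H5/H6 trans); an equilibrating pair of C2 anomers
Conditions: hν 365 nm LED, FEP flow coil, 2 mM in degassed toluene, naphthalene (0.2 M, triplet quencher), –20 °C
Reagents that add atoms: none
Why: Proposed new method: singlet nπ* excitation of the remote β-methyl enal triggers the 1,5-H shift known from photodeconjugation and gives the (Z)-dienol HO–C2H=C1H–C10(=C14H2), which turns an inert acceptor alkene into an electron-rich enol. This enol is captured in the ground state by the tethered alkylidene-malonaldehyde in an inverse-demand oxa-Diels–Alder reaction (C1→C5, formyl O→C2), so C5 is attacked as an electrophile and never carries spin next to the cyclopropane. The tether enforces the fused mode, because reaction at C10=C14 would need a bridged transition state. The dienol from the Z-enal (H taken from C9) would need a trans-cycloheptene and simply reverts. C4 ends anti to the endo-methyl of C11, which sets C5, and the short cis-cyclopropane tether gives the cis C1/C5 fusion. The closest known reaction types are photoenolization/Diels–Alder of o-alkyl aryl ketones, photodeconjugation of enoates and enones, and the thermal domino Knoevenagel/intramolecular hetero-Diels–Alder reaction.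

**Step 9**
Reactants: 11
Product: 12, (10S)-spiro-epoxy lactol aldehyde (epoxide O on the face bearing C2, C14 syn to H1)
Conditions: VO(acac)2 (5 mol %), t-BuOOH (1.3 equiv, decane), CH2Cl2, 0 °C
Reagents that add atoms: tert-butyl hydroperoxide, CC(C)(C)OO
Why: Hydroxyl-directed vanadium epoxidation uses the lactol OH as a homoallylic director, so oxygen is delivered from the face on which C2 sits, and the push–pull C3=C4 enol ether is too electron-poor to react.

**Step 10**
Reactants: 12
Product: 13, plagiochilin A
Conditions: DIBAL-H (2.5 equiv), CH2Cl2, –78 °C; then pyridine, DMAP, Ac2O, –78 → –20 °C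
Reagents that add atoms: acetic anhydride, CC(=O)OC(C)=O
Why: In this reductive acetylation (aluminium-alkoxide trapping), DIBAL-H deprotonates the lactol and 1,2-reduces the C15 aldehyde, both aluminium alkoxides are acetylated in situ, and the C2 acetate takes the iridoid-type 1,2-trans arrangement (H1/H2 trans) favoured by the anomeric effect and by sterics.

## Compound list
1 | (S)-(+)-carvone | CC1=CC[C@@H](CC1=O)C(C)=C | starting material
2 | (5S)-5-(2-chloropropan-2-yl)-2-methylcyclohex-2-en-1-one | CC1=CC[C@@H](CC1=O)C(C)(C)Cl | intermediate
3 | (1R,6S)-car-3-en-2-one | CC1=CC[C@H]2[C@@H](C1=O)C2(C)C | intermediate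
4 | (1R,6S)-3-hydroxycaran-2-one (C3 epimers) | CC1(O)CC[C@H]2[C@@H](C1=O)C2(C)C | intermediate
5 | methyl (1R,3S)-2,2-dimethyl-3-(3-oxobutyl)cyclopropane-1-carboxylate | COC(=O)[C@@H]1[C@H](CCC(C)=O)C1(C)C | intermediate
6 | diethyl (cyanomethyl)phosphonate | CCOP(=O)(CC#N)OCC | starting material
7 | E-unsaturated nitrile ester | COC(=O)[C@@H]1[C@H](CC/C(C)=C/C#N)C1(C)C | intermediate
8 | dialdehyde | O=C[C@@H]1[C@H](CC/C(C)=C/C=O)C1(C)C | intermediate
9 | sodium malonaldehyde | [Na+].[O-]/C=C/C=O | starting material
10 | alkylidene-malonaldehyde enal | O=CC(C=O)=C[C@@H]1[C@H](CC/C(C)=C/C=O)C1(C)C | intermediate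
11 | tricyclic lactol aldehyde (major anomer drawn) | O=CC1=CO[C@H](O)[C@@H]2[C@H]1[C@@H]1[C@H](CCC2=C)C1(C)C | intermediate
12 | epoxy lactol aldehyde | O=CC1=CO[C@H](O)[C@@H]2[C@H]1[C@@H]1[C@H](CC[C@@]23CO3)C1(C)C | intermediate
13 | plagiochilin A | CC(=O)OCC1=CO[C@H](OC(C)=O)[C@@H]2[C@H]1[C@@H]1[C@H](CC[C@@]23CO3)C1(C)C | target

## Summary
Total steps: 10. Longest linear sequence: 10.

Steps most likely to fail:
1. **Step 8 (the new step).**
   - Risks: the dienol may revert faster than it cyclises. The cyclopropyl-conjugated heterodiene is also excited at 365 nm and could open or epimerise the cyclopropane through its triplet state.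
   - Fallback (known chemistry, no light): convert 8 into its 1-silyloxydiene (TBSOTf, Et3N). Then run the established thermal domino Knoevenagel/intramolecular oxa-Diels–Alder reaction with 9 (ethylenediammonium diacetate, rt) and hydrolyse the silyl acetal to 11. This adds one step.
2. **Step 7.**
   - Risks: the alkylidene-malonaldehyde is fragile, selectivity between the two aldehydes may be imperfect, and C6 could epimerise.
   - Fallback: change the C3 building block to sodium methyl formylacetate. This gives an isolable 2-formylacrylate heterodiene whose C15 is an ester, and that ester is reduced in step 10 with extra DIBAL-H.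
3. **Step 9.**
   - Risks: facial selectivity at C10 may be poor, or the lactol may be oxidised.
   - Fallback: acetylate C2 first, then use the halohydrin route (NBS/H2O, then K2CO3). Bromonium forms on the open face, so the oxygen enters anti to it, which is stereocomplementary to a direct peracid epoxidation from that open face. C15 is then reduced (NaBH4/CeCl3) and acetylated in separate steps.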